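3 questions are put to Thursday's flask, and one ratio serves for each.

- Thursday's: D 0.10 M; G 0.050 M; the very flask that is asked about, followed so far
- flask: D 0.10 M; G 0.0500 M; time 1.0 h

- Thursday's (time / min: Z / %, J / %): 2.00: 6.1, 1.2; 4.00: 8.8, 1.8; 6.00: 10.7, 2.7; 8.00: 13.0, 4.2; 10.0: 14.0, 5.1; 12.0: 14.5, 6.2

(readings scatter by 0.3 percentage points)

* equivalents of G to D, everything else as given, that leave most Z at 1.0 h
* the amount of Z then, in percent of the D charged
* the amount of Z with the amounts as given

- steps thought possible: D + G -> Z; G -> X; G + Z -> J; D <-> Q; G + J <-> L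

Making Z and making J each take one G, so G cancels when the two rates are compared at one moment. Let P be the fraction of charged D not yet in Z, J or L, that is D and Q together. If D stays a fixed part of P, the share of fresh Z passed on to J is w = S·Z/P, with S a constant of the two steps, defined and read below. As Z climbs and P falls, w drifts up to 1, where Z stops at Z = P/S. Integrating gives that peak as 1/S^(S/(S−1)).

Time does not stand in this peak. S matters: values of 2, 3 and 4 give peaks of 25.0%, 19.2% and 15.7%.

Between 8.00 min and 12.0 min in Thursday's readings, w reads 0.571, around P = 80.9%. So the selectivity factor S, the pace of Z going on to J per unit of Z over that of P giving Z per unit of P, reads 3.30. This reckoning of my own puts the peak at 18.0%, costing 0.629 equivalents of G. If the charged G is consumed, P comes near 0.667, and the same integral then gives 17.6% at the charged amounts.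

The forecast says 0.62 equiv (0.52 equiv to 0.85 equiv), 17.8% (16% to 20%) and 17% (15.3% to 18.7%): “Z peaks flatly near 17.5–18%”.

The flask gives 0.652 equiv, 18.4% and 17.9%.

    D + G → Z (k = 0.0261 L mol⁻¹ s⁻¹)
    G → X (k = 7.17 × 10⁻⁶ s⁻¹)
    G + Z → J (k = 0.0298 L mol⁻¹ s⁻¹)
    D ⇌ Q (K = 1.80, k = 0.0285 s⁻¹)
    G + J ⇌ L (K = 4.24 L mol⁻¹, k = 0.00460 L mol⁻¹ s⁻¹)

At 1.00 h, Thursday's flask holds Z at 17.9% against P of 66.7%, so w stands at 0.884, with G at 1.66% of its charge. The neighbour with 0.060 M of D has 0.833 equivalents of G, more than the peak's cost. Its P at 1.00 h is 53.7% and its w is 1.11, past 1, with G at 8.82% of its charge. That neighbour holds J at 27.4% and Z at 18.1%.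

(The readings are calculated for an exercise; scatter was added.)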